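**Assumptions.** (1) The target is 2-[(3R,5R)-3,5-dimethyl-5-((8E… all-E)-decatrienyl-type chain)-1,2-dioxolan-3-yl]acetic acid. The two methyls are cis and the CH2CO2H and chain groups are cis. (2) The catalyst pseudoenantiomers named below are a starting guess; in practice the hand that gives (5R), and the IDPi enantiomer that gives 3R, are found by screening.

## Retrosynthetic overview
1. The acid is disconnected at the C(a)=C(b) bond of the triene (Julia–Kocienski). The partners are the tetrazolyl sulfone 13 and commercial (2E,4E)-heptadienal 14, and this is the last step.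
2. The CH2CO2H arm comes from a terminal allyl group (RuO4 cleavage). The allyl group is delivered by a catalyst-controlled allylation of the peroxycarbenium ion from hemiketal 8, which makes the C3 quaternary centre.
3. The only ring, the 1,2-dioxolane, and the C5 quaternary stereocentre come from an organocatalytic peroxy-Michael addition of H2O2 to (E)-enone 6, trapped as a peroxyhemiketal.
4. Enone 6 comes from Negishi methylalumination and acylation of alkyne 3, which is made from 10-undecyn-1-ol and a tetrazolyl thiol.

## Route

**Step 1**
Reactants: 1 (10-undecyn-1-ol); 2 (1-phenyl-1H-tetrazole-5-thiol, PTSH)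
Product: 3 (5-(undec-10-yn-1-ylsulfanyl)-1-phenyl-1H-tetrazole)
Conditions: PPh3, DIAD, THF, 0 °C → rt
Reagents that add atoms: none (PTSH is the reactant)
Why: Mitsunobu thioetherification converts the primary alcohol into the PT-sulfide, which becomes the olefination handle; the alkyne is untouched.

**Step 2**
Reactants: 3
Product: 6 ((E)-4-methyl-13-[(1-phenyl-1H-tetrazol-5-yl)sulfanyl]tridec-3-en-2-one)
Conditions: (i) 4, Cp2ZrCl2 (10 mol %), ClCH2CH2Cl, 0 °C → rt; remove volatiles; (ii) ZnCl2, 5, Pd(PPh3)4 (5 mol %), THF, 0 °C → rt
Reagents that add atoms: 4 Me3Al (C[Al](C)C); 5 acetyl chloride (CC(=O)Cl)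
Why: Zr-catalysed syn-methylalumination puts Me and Al cis, so Al is trans to the chain. Transmetalation to Zn and Pd-catalysed acylation (Negishi acylation) then gives the stereodefined (E)-β,β-dialkyl methyl enone; excess Me3Al covers the weakly basic tetrazolyl sulfide.

**Step 3**
Reactants: 6
Product: 8 ((5R)-3,5-dimethyl-5-{9-[(1-phenyltetrazol-5-yl)sulfanyl]nonyl}-1,2-dioxolan-3-ol, C3 epimers about 1:1)
Conditions: 30 % aq. H2O2 (5 equiv), 9-amino-9-deoxy-epi-quinine (20 mol %), TFA (40 mol %), PhMe, 5 °C, 72 h
Reagents that add atoms: 7 hydrogen peroxide (OO)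
Why: Primary-amine iminium activation with H2O2 delivered by the protonated quinuclidine gives an enantioselective peroxy-Michael addition to the β-carbon. This sets the C5 quaternary centre, and the β-hydroperoxy ketone cyclises at once to the 1,2-dioxolan-3-ol (hemiketalisation), which blocks epoxide formation. It extends known cinchona-amine peroxidation to a β,β-dialkyl methyl enone.

**Step 4**
Reactants: 8
Product: 10 ((3S,5R)-3-allyl-3,5-dimethyl-5-{9-[(1-phenyltetrazol-5-yl)sulfanyl]nonyl}-1,2-dioxolane; same spatial arrangement as the target, and the descriptor is S only because allyl ranks below C4)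
Conditions: 9, chiral IDPi catalyst (5 mol %), cyclohexane/PhMe, −30 °C, 48 h
Reagents that add atoms: 9 allyltrimethylsilane (C=CC[Si](C)(C)C)
Why: Proposed new method: a confined chiral Brønsted acid (IDPi) ionises the hemiketal to a 1,2-dioxolan-3-yl peroxycarbenium ion paired with the chiral anion, and allylTMS adds by a Hosomi–Sakurai pathway; both C3 epimers converge through the cation. Because C5 carries only Me versus CH2R, the two faces of the C3 cation are nearly enantiotopic, so the anion can set C3 (allyl cis to the C5 chain, methyls cis) without relying on substrate bias. The closest known chemistry is Lewis-acid allylation of peroxyketals via peroxycarbenium ions and IDPi-catalysed additions of allylsilane to in situ oxocarbenium ions.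

**Step 5**
Reactants: 10
Product: 13 (2-[(3R,5R)-3,5-dimethyl-5-{9-[(1-phenyltetrazol-5-yl)sulfonyl]nonyl}-1,2-dioxolan-3-yl]acetic acid)
Conditions: RuCl3·xH2O (5 mol %), NaIO4 (8 equiv), MeCN/EtOAc/H2O, 0 °C → rt, 1 h
Reagents that add atoms: 11 sodium periodate ([Na+].[O-]I(=O)(=O)=O); 12 water (O)
Why: RuO4 cleaves the terminal alkene to the carboxylic acid with loss of one carbon, which turns C3–allyl into C3–CH2CO2H, and it oxidises the sulfide to the sulfone in the same pot. The quaternary stereocentres and the tertiary dialkyl peroxide are untouched, and the conditions are acidic, so the β-peroxy acid cannot undergo retro-Michael epimerisation.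

**Step 6**
Reactants: 13; 14 ((2E,4E)-hepta-2,4-dienal)
Product: 15 (target, (3R,5R)-acid with the all-E trienyl chain)
Conditions: KHMDS (3.0 equiv, added to a mixture of 13 and 14), DME, −60 °C → rt; then aq. NaH2PO4 to pH about 4, 0 °C
Reagents that add atoms: none
Why: Julia–Kocienski olefination of the alkyl PT-sulfone with the conjugated enal gives the E-alkene and extends the chain to the (E,E,E)-triene. The first equivalent of base forms the carboxylate, which cannot be enolised and so protects the β-peroxy acid, and the unchanged aldehyde supplies the two existing E-alkenes.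

## Compound list
1 | 10-undecyn-1-ol | C#CCCCCCCCCCO | starting material
2 | 1-phenyl-1H-tetrazole-5-thiol | Sc1nnnn1-c1ccccc1 | starting material
3 | 5-(undec-10-yn-1-ylsulfanyl)-1-phenyltetrazole | C#CCCCCCCCCCSc1nnnn1-c1ccccc1 | intermediate
4 | trimethylaluminium | C[Al](C)C | reagent
5 | acetyl chloride | CC(=O)Cl | reagent
6 | (E)-4-methyl-13-(PT-sulfanyl)tridec-3-en-2-one | CC(=O)/C=C(\C)CCCCCCCCCSc1nnnn1-c1ccccc1 | intermediate
7 | hydrogen peroxide | OO | reagent
8 | (5R)-3,5-dimethyl-5-[9-(PT-sulfanyl)nonyl]-1,2-dioxolan-3-ol (C3 epimers) | c1ccccc1-n1nnnc1SCCCCCCCCC[C@]2(C)CC(C)(O)OO2 | intermediate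
9 | allyltrimethylsilane | C=CC[Si](C)(C)C | reagent
10 | (3S,5R)-3-allyl-3,5-dimethyl-5-[9-(PT-sulfanyl)nonyl]-1,2-dioxolane | c1ccccc1-n1nnnc1SCCCCCCCCC[C@]2(C)C[C@](C)(CC=C)OO2 | intermediate
11 | sodium periodate | [Na+].[O-]I(=O)(=O)=O | reagent
12 | water | O | reagent
13 | 2-[(3R,5R)-3,5-dimethyl-5-[9-(PT-sulfonyl)nonyl]-1,2-dioxolan-3-yl]acetic acid | c1ccccc1-n1nnnc1S(=O)(=O)CCCCCCCCC[C@]2(C)C[C@](C)(CC(=O)O)OO2 | intermediate
14 | (2E,4E)-hepta-2,4-dienal | CC/C=C/C=C/C=O | starting material
15 | target: 2-[(3R,5R)-3,5-dimethyl-5-((E,E,E)-dodeca-trienyl-type chain)-1,2-dioxolan-3-yl]acetic acid | CC/C=C/C=C/C=C/CCCCCCCC[C@]1(C)C[C@](C)(CC(=O)O)OO1 | target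

**Totals.** Total steps: 6. Longest linear sequence: 6 (from 10-undecyn-1-ol).

## Three steps most likely to fail
1. **Step 4 (proposed new allylation).** The strong acid may fragment the peroxycarbenium ion, or the catalyst may give poor facial control. *Fallback (known chemistry):* TMSOTf- or TiCl4-mediated allylTMS addition to 8 (or its methyl peroxyketal) at −78 °C, then separation of the cis diastereomer by preparative HPLC, so the selectivity comes from separation rather than catalyst control.
2. **Step 3 (enantioselective peroxidation of the β,β-dialkyl enone).** Me versus CH2R discrimination may give low ee, or Weitz–Scheffer epoxide may form. *Fallback:* run steps 3 and 4 with an achiral amine catalyst and resolve the stereoisomers of 10 by preparative chiral-phase HPLC.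
3. **Step 5 (RuO4 double oxidation).** Low-valent Ru may decompose the peroxide, or the chain may be over-oxidised. *Fallback:* three discrete steps: mCPBA oxidation of the sulfide to the sulfone, ozonolysis of the allyl group with Me2S work-up, then Pinnick oxidation (NaClO2, NaH2PO4, 2-methyl-2-butene).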